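**Assumption.** The ring is numbered C1 (carbonyl carbon), C2=C3, C4 (acetoxy carbon), C5 (fully substituted carbon), with C1′ for the side-chain carbinol. Methyl (2S)-oxirane-2-carboxylate, 1-bromotridecane and allylmagnesium bromide solution are taken as purchasable.

## Analysis of the target

Compound 16 is a cyclopent-2-en-1-one with an acetoxy group on C4 and a fully substituted C5 that carries a tertiary hydroxyl and a 1-hydroxypentadecyl chain. The three stereocentres are contiguous: C4 (R), C5 (S) and C1′ (S). The C4 acetate is trans to the C5 hydroxyl and therefore cis to the side chain. The γ-acyloxy enone is a Michael acceptor with a base-labile ester that can migrate to the neighbouring hydroxyls, and the tertiary α-ketol tolerates neither strong base nor strong acid. C5 has no hydrogen, so its configuration cannot be corrected later by epimerisation; it has to be set relative to C1′ in the step that creates it. The route rests on one feature: the oxygen on C1 and the oxygen on C4 are 1,4-related across the C2=C3 alkene and sit on the two ring neighbours of C5. If these two oxygens were equivalent, C5 would not be stereogenic within the ring, so the ring can be made as a cis-1,4-dioxygenated cyclopentene from a diene and differentiated afterwards. Tying the C5 and C1′ oxygens into a dioxolane turns C5 into a spiro carbon with two different faces (oxygen against branched carbon), and C1′ then becomes the single purchased source of chirality.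

## Retrosynthetic reasoning

**16 to 15.** The last bonds cut are the two C–O bonds of the isopropylidene ketal joining the C5 and C1′ oxygens. Keeping the diol masked to the end prevents acyl migration during the ester-forming step, and the same ketal is the control element of every stereoselective step before it. The forward reaction has to hydrolyse the ketal with cold aqueous acid without touching the allylic ester.

**15 to 14.** The C4–O bond is disconnected with inversion, which leads to 14, where the C4 hydroxyl is cis to the dioxolane oxygen on the spiro carbon. The cut is made here because the ring-forming oxygenation can only deliver the C4 oxygen cis to the C5 oxygen, while the target has it trans. The forward reaction is a substitution at a hindered allylic carbon; C5 has no hydrogen, so elimination is not a competing path.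

**14 to 13.** The C1 carbonyl and the C4 hydroxyl are traced back to a single O–O bridge in 13. No skeletal bond is cut. What is gained is a precursor whose two bridgeheads differ only through C1′. The forward reaction must remove the bridgehead hydrogen on the side away from the tetradecyl chain; that choice alone fixes C5.

**13 to 12.** This is the key disconnection. Both ring C–O bonds (C1–O and C4–O) are cut at once in a retro-(4+2) step, leaving the spiro diene 12. No other cut removes two heteroatom bonds, one ring and three stereocentres together while arriving at a precursor without ring stereocentres. The forward photooxygenation has to add to the diene face that carries the dioxolane oxygen.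

**12 to 9.** The two double bonds of 12 are traced, through allylic bromide 11 and dibromide 10, to the single alkene of cyclopentene 9. No C–C bond is cut. The gain is a stable precursor from which the dimerisation-prone diene is released only immediately before use.

**9 to 8.** The ring alkene is cut by retro-metathesis to the gem-diallyl dioxolane 8. The five-membered ring closes easily in the forward direction because both olefin arms sit on the same carbon.

**8 to 4 and 5.** Removal of the ketal gives diol 7. Cutting the two C–C bonds at its tertiary carbinol leads, through ketone 6, to ester 4 and two equivalents of 5. The ester carbon becomes C5 of the target; it is not stereogenic at this stage, so nothing has to be controlled.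

**4 to 2 and 1.** The C3–C4 bond of the hydroxy ester is cut, giving epoxide 2 and the tridecyl nucleophile 3 made from 1. The C1′ stereocentre is bought with 2, and the forward reaction only has to open the epoxide at its unsubstituted carbon.

## Alternatives that were turned down

**Alternative 1:** ring-closing metathesis. The C2=C3 bond is cut, leading to an open-chain precursor with an acryloyl carbon as C1 and a vinyl group on C4. C5 would be set earlier by adding a carbon nucleophile to an acyclic ketone flanked by the two ether-bearing stereocentres. In the forward step the second-generation Grubbs catalyst RuCl2(=CHPh)(PCy3)(H2IMes) joins the two vinyl groups to give A1, (4R,5S)-5-[(1S)-1-(benzyloxy)pentadecyl]-5-hydroxy-4-[(4-methoxybenzyl)oxy]cyclopent-2-en-1-one.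
- For: the ring closure is dependable and touches no stereocentre, and the trans C4/C5 relation is built directly, so no inversion is needed. On that point it is stronger than the chosen route.
- Against: all three stereocentres must be made in an open chain. The ketone that becomes C5 has two α-alkoxy centres of nearly equal steric and chelating demand, so face selection there has no firm basis. An acryloyl group next to a fully substituted carbon is a slow metathesis partner. After A1 the two ethers must be removed in order around an enone and an allylic acetate, which rules out hydrogenolysis of the benzyl ether.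
- Comparison: the chosen route is shorter, uses one protecting group, and sets C5 by a steric difference fixed in a rigid spiro ring instead of by acyclic face selection.

**Alternative 2:** photochemical ring contraction of a 4-pyranone. The C3–C4 bond and the C5–OH bond are cut, leading to a 3-substituted 4-pyranone that carries the silyl-protected side chain. On irradiation in water-rich solvent the two carbons next to the pyran oxygen bond to each other, giving an epoxide-bridged oxyallyl zwitterion. Water adds at the substituted terminus anti to the epoxide, and the epoxide opens to the C4 hydroxyl, giving A2, (4R,5R)-5-[(1S)-1-(tert-butyldimethylsilyloxy)pentadecyl]-4,5-dihydroxycyclopent-2-en-1-one.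
- For: it is the shortest of all the routes considered, delivers the trans-diol directly with a free C4 hydroxyl ready for acetylation, and needs no inversion. It is stronger than the chosen route in step count and in the C4/C5 relation.
- Against: the only element that can set the absolute sense of the ring is the exocyclic C1′ centre acting on a flat excited pyranone, so both ring diastereomers must be expected. The site of water capture (substituted or unsubstituted terminus) is not secured. The enone product absorbs light and can react further, and the reaction needs high dilution.
- Comparison: the chosen route gives up brevity and accepts an inversion in exchange for control of the ring configuration relative to C1′.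

**Alternative 3:** rhodium-catalysed trans-hydroacylation. The C1–C2 bond is cut, leading to an open-chain 4-alkynal in which the aldehyde sits on the fully substituted C5, C4 is a propargylic acetate and the alkyne carries a silyl cap. A cationic monovalent rhodium complex such as [Rh(dppe)]2(BF4)2 inserts into the aldehyde C–H bond and adds it trans across the alkyne, closing the ring to A3, (4S,5S,6R)-2,2-dimethyl-9-oxo-4-tetradecyl-8-(trimethylsilyl)-1,3-dioxaspiro[4.4]non-7-en-6-yl acetate.
- For: every stereocentre, including the C4 acetate in its final configuration, is in place before cyclisation, the closure is atom-economic, and A3 is two steps from the target. On C4 it is at least as strong as the chosen route.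
- Against: the alkynal precursor, with an α-oxygenated quaternary aldehyde carbon next to a propargylic acetate, needs a long acyclic sequence. An acyl rhodium hydride from so hindered an aldehyde is prone to decarbonylation, and the propargylic ester can migrate under cationic rhodium. The silyl group must later be removed from an α-silyl enone beside a base-sensitive γ-acetate.
- Comparison: the chosen route reaches the ring from a simple spiro diene in one oxygenation and places its risk in a well-precedented cycloaddition rather than in an organometallic step on a crowded substrate.

Key step: step 7

## Route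

Step 1
Reactants: 1 1-bromotridecane; 2 methyl (2S)-oxirane-2-carboxylate
Product: 4 methyl (2S)-2-hydroxyhexadecanoate, via tridecylmagnesium bromide 3 (not isolated)
Conditions: Mg, THF, 45 °C; then 2, CuBr·SMe2 (10 mol%), THF, −40 °C; aq. NH4Cl
Reagents that add atoms: none
Why: Copper-catalysed Grignard opening of a glycidic ester; the organocopper species attacks the unsubstituted epoxide carbon faster than the Grignard reagent adds to the ester at low temperature, and the stereocentre is not touched, so its configuration passes unchanged into 4.

Step 2
Reactants: 4 methyl (2S)-2-hydroxyhexadecanoate; 5 allylmagnesium bromide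
Product: 7 (5S)-4-(prop-2-en-1-yl)nonadec-1-ene-4,5-diol, via (5S)-5-hydroxynonadec-1-en-4-one 6 (not isolated)
Conditions: 5 (3.3 equiv), Et2O–THF, −20 → 0 °C; aq. NH4Cl
Reagents that add atoms: none
Why: Double Grignard addition to an ester; the first equivalent deprotonates the hydroxyl (the alkoxide protects the α-centre against enolisation) and the next two add through ketone 6, and the new carbinol carbon carries two identical allyl groups, so it is not stereogenic.

Step 3
Reactants: 7 (5S)-4-(prop-2-en-1-yl)nonadec-1-ene-4,5-diol
Product: 8 (5S)-2,2-dimethyl-4,4-di(prop-2-en-1-yl)-5-tetradecyl-1,3-dioxolane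
Conditions: Me2C(OMe)2, PPTS (cat.), CH2Cl2, rt
Reagents that add atoms: 2,2-dimethoxypropane, COC(C)(C)OC
Why: Acid-catalysed transketalisation of a 1,2-diol; the five-membered dioxolane forms readily and locks the two oxygens that later become the C5 and C1′ hydroxyls into one ring.

Step 4
Reactants: 8 (5S)-2,2-dimethyl-4,4-di(prop-2-en-1-yl)-5-tetradecyl-1,3-dioxolane
Product: 9 (4S)-2,2-dimethyl-4-tetradecyl-1,3-dioxaspiro[4.4]non-7-ene
Conditions: second-generation Grubbs catalyst RuCl2(=CHPh)(PCy3)(H2IMes) (2 mol%), CH2Cl2, 40 °C
Reagents that add atoms: none
Why: Ring-closing metathesis of a gem-diallyl unit to a cyclopentene, driven by loss of ethene and helped by the geminal substitution; the ketal is inert to the catalyst.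

Step 5
Reactants: 9 (4S)-2,2-dimethyl-4-tetradecyl-1,3-dioxaspiro[4.4]non-7-ene
Product: 10 (4S,7R,8R)-7,8-dibromo-2,2-dimethyl-4-tetradecyl-1,3-dioxaspiro[4.4]nonane (trans-dibromide; the (4S,7S,8S) isomer forms alongside and is carried on together)
Conditions: Br2, NaHCO3, CH2Cl2, −78 °C
Reagents that add atoms: bromine, BrBr
Why: Anti addition of bromine through a bromonium ion gives the trans-dibromide as two diastereomers that both lead to the same diene; solid NaHCO3 protects the ketal from traces of HBr.

Step 6
Reactants: 10 (4S,7R,8R)-7,8-dibromo-2,2-dimethyl-4-tetradecyl-1,3-dioxaspiro[4.4]nonane
Product: 12 (4S)-2,2-dimethyl-4-tetradecyl-1,3-dioxaspiro[4.4]nona-6,8-diene, via (4S)-8-bromo-2,2-dimethyl-4-tetradecyl-1,3-dioxaspiro[4.4]non-6-ene 11 (not isolated)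
Conditions: KOtBu (3 equiv), THF–DMSO, 0 °C; cold pentane work-up, solution used at once
Reagents that add atoms: none
Why: Two successive E2 eliminations; in the trans-dibromide each bromine has an anti hydrogen only on the neighbouring methylene group, so the first elimination gives allylic bromide 11 and not a vinyl bromide, the second gives the 1,3-diene, and the bulky alkoxide disfavours substitution.

Step 7
Reactants: 12 (4S)-2,2-dimethyl-4-tetradecyl-1,3-dioxaspiro[4.4]nona-6,8-diene
Product: 13 (5′S)-2′,2′-dimethyl-5′-tetradecylspiro[2,3-dioxabicyclo[2.2.1]hept-5-ene-7,4′-[1,3]dioxolane] with the peroxide bridge syn to the dioxolane oxygen O3′ (kept in solution at −78 °C)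
Conditions: O2, 5,10,15,20-tetraphenylporphyrin (cat.), visible light, CH2Cl2, −78 °C
Reagents that add atoms: dioxygen, O=O
Why: Energy transfer from the excited porphyrin gives singlet dioxygen, which adds suprafacially in a concerted (4+2) step to the s-cis-locked diene of 12 and forms the C1–O and C4–O bonds together. The closest known reaction type is the sensitised photooxygenation of cyclopentadienes and spiro-annulated cyclopentadienes to 2,3-dioxabicyclo[2.2.1]hept-5-enes. The new ring is closed by intermolecular cycloaddition, both oxygen atoms bonding in one step, so the 1,2-dioxolane ring and the bicyclic bridge arise together without a separate ring-closing event. The three new stereocentres (the two bridgeheads and the spiro carbon) are fixed by one decision, the π-face: the peroxide should form syn to the dioxolane oxygen on the spiro carbon, because on the other face the first methylene of the tetradecyl chain, held in place by the dioxolane, lies directly under one diene terminus, and because 5-oxygenated cyclopentadienes are known to take up dienophiles syn to oxygen. The step needs face selectivity and chemoselectivity; the latter is secured by the absence of hydrogen on the spiro carbon (no ene reaction, no 1,5-hydrogen shift) and by working dilute at −78 °C, where Diels–Alder dimerisation of 12 and thermal rearrangement of 13 are slow. The two bridgeheads are not yet told apart here; that is left to step 8.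

Step 8
Reactants: 13 (5′S)-2′,2′-dimethyl-5′-tetradecylspiro[2,3-dioxabicyclo[2.2.1]hept-5-ene-7,4′-[1,3]dioxolane]
Product: 14 (4S,5R,9S)-9-hydroxy-2,2-dimethyl-4-tetradecyl-1,3-dioxaspiro[4.4]non-7-en-6-one
Conditions: Et3N (1.2 equiv), CH2Cl2, −78 → −30 °C (added to the cold solution from step 7 after purging with argon)
Reagents that add atoms: none
Why: Kornblum–DeLaMare rearrangement; the amine removes a bridgehead hydrogen antiperiplanar to the O–O bond in an E2-like step, giving the ketone at that carbon and the hydroxyl at the other. The bridgehead on the side of the dioxolane C–H is open whereas the other is screened by the first methylene of the tetradecyl chain, so the ketone should form remote from the chain, which fixes the spiro carbon in the sense required for C5 and leaves the new hydroxyl cis to the dioxolane oxygen.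

Step 9
Reactants: 14 (4S,5R,9S)-9-hydroxy-2,2-dimethyl-4-tetradecyl-1,3-dioxaspiro[4.4]non-7-en-6-one
Product: 15 (4S,5S,6R)-2,2-dimethyl-9-oxo-4-tetradecyl-1,3-dioxaspiro[4.4]non-7-en-6-yl acetate
Conditions: AcOH, PPh3, DIAD, toluene, 0 °C → rt
Reagents that add atoms: acetic acid, CC(=O)O
Why: Mitsunobu esterification; acetate displaces the alkoxyphosphonium group at the allylic carbinol carbon in an SN2 step with inversion, turning the cis oxygen into the trans acetate of the target, while the neighbouring spiro carbon has no hydrogen (no elimination) and the conjugated alkene offers no SN2′ path.

Step 10
Reactants: 15 (4S,5S,6R)-2,2-dimethyl-9-oxo-4-tetradecyl-1,3-dioxaspiro[4.4]non-7-en-6-yl acetate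
Product: 16 (4R,5S)-4-acetoxy-5-hydroxy-5-[(1S)-1-hydroxypentadecyl]cyclopent-2-en-1-one
Conditions: TFA–H2O (9:1), CH2Cl2, 0 °C
Reagents that add atoms: none
Why: Acid-catalysed ketal hydrolysis; the allylic acetate and the enone tolerate cold aqueous acid for the short time needed, and no stereocentre is touched.

## Compound list

1 | 1-bromotridecane | CCCCCCCCCCCCCBr | starting material
2 | methyl (2S)-oxirane-2-carboxylate | COC(=O)[C@@H]1CO1 | starting material
3 | tridecylmagnesium bromide | CCCCCCCCCCCCC[Mg]Br | intermediate (not isolated)
4 | methyl (2S)-2-hydroxyhexadecanoate | CCCCCCCCCCCCCC[C@H](O)C(=O)OC | intermediate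
5 | allylmagnesium bromide | C=CC[Mg]Br | starting material
6 | (5S)-5-hydroxynonadec-1-en-4-one (present as its magnesium alkoxide) | CCCCCCCCCCCCCC[C@H](O)C(=O)CC=C | intermediate (not isolated)
7 | (5S)-4-(prop-2-en-1-yl)nonadec-1-ene-4,5-diol | CCCCCCCCCCCCCC[C@H](O)C(O)(CC=C)CC=C | intermediate
8 | (5S)-2,2-dimethyl-4,4-di(prop-2-en-1-yl)-5-tetradecyl-1,3-dioxolane | CCCCCCCCCCCCCC[C@@H]1OC(C)(C)OC1(CC=C)CC=C | intermediate
9 | (4S)-2,2-dimethyl-4-tetradecyl-1,3-dioxaspiro[4.4]non-7-ene | CCCCCCCCCCCCCC[C@@H]1OC(C)(C)OC12CC=CC2 | intermediate
10 | (4S,7R,8R)-7,8-dibromo-2,2-dimethyl-4-tetradecyl-1,3-dioxaspiro[4.4]nonane (trans; accompanied by the (4S,7S,8S) isomer) | CCCCCCCCCCCCCC[C@@H]1OC(C)(C)OC12C[C@@H](Br)[C@H](Br)C2 | intermediate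
11 | (4S)-8-bromo-2,2-dimethyl-4-tetradecyl-1,3-dioxaspiro[4.4]non-6-ene (mixture of isomers at C5 and C8) | CCCCCCCCCCCCCC[C@@H]1OC(C)(C)OC12C=CC(Br)C2 | intermediate (not isolated)
12 | (4S)-2,2-dimethyl-4-tetradecyl-1,3-dioxaspiro[4.4]nona-6,8-diene | CCCCCCCCCCCCCC[C@@H]1OC(C)(C)OC12C=CC=C2 | intermediate
13 | (5′S)-2′,2′-dimethyl-5′-tetradecylspiro[2,3-dioxabicyclo[2.2.1]hept-5-ene-7,4′-[1,3]dioxolane], peroxide bridge syn to O3′ | CCCCCCCCCCCCCC[C@@H]1OC(C)(C)O[C@@]12[C@H]3C=C[C@@H]2OO3 | intermediate
14 | (4S,5R,9S)-9-hydroxy-2,2-dimethyl-4-tetradecyl-1,3-dioxaspiro[4.4]non-7-en-6-one | CCCCCCCCCCCCCC[C@@H]1OC(C)(C)O[C@@]12C(=O)C=C[C@@H]2O | intermediate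
15 | (4S,5S,6R)-2,2-dimethyl-9-oxo-4-tetradecyl-1,3-dioxaspiro[4.4]non-7-en-6-yl acetate | CCCCCCCCCCCCCC[C@@H]1OC(C)(C)O[C@@]12C(=O)C=C[C@H]2OC(C)=O | intermediate
16 | (4R,5S)-4-acetoxy-5-hydroxy-5-[(1S)-1-hydroxypentadecyl]cyclopent-2-en-1-one | CCCCCCCCCCCCCC[C@H](O)[C@@]1(O)C(=O)C=C[C@H]1OC(C)=O | target

## Step count and least certain steps

Total: 10 steps. Longest linear sequence: 10 steps (from 1 and 2 to 16).

**Step 7 (key step).** Diels–Alder dimerisation of the diene before or during oxygenation, partial addition to the face of the branched carbon, or thermal rearrangement of the strained peroxide on warming would each reduce the amount of usable 13. The fallback avoids both the free diene and the peroxide and sets out from the stable cyclopentene 9. Allylic C–H oxidation at both ring methylene groups with Rh2(cap)4 (dirhodium tetrakis(caprolactamate)) and t-BuOOH, running through the enone, should give (4S)-2,2-dimethyl-4-tetradecyl-1,3-dioxaspiro[4.4]non-7-ene-6,9-dione F1. In F1 both ring oxygens are carbonyls, so face and bridgehead questions are moved to a later reduction. F1 is then taken on by the reduction and acetylation described under step 9 and comes back to the route at 15.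

**Step 8.** The amine may remove the chain-side bridgehead hydrogen as well, so that both bridgeheads are oxidised and C5 is formed in both senses; the peroxide may also rearrange thermally faster than it is deprotonated. A bulkier or cinchona-derived quinuclidine base is the first adjustment within the step. The fallback separates O–O cleavage from oxidation and sets out from 13:
- Reduction with thiourea at −78 °C should give the stable cis-diol (4S)-2,2-dimethyl-4-tetradecyl-1,3-dioxaspiro[4.4]non-7-ene-6,9-diol F2, with both hydroxyls cis to the dioxolane oxygen on the spiro carbon.
- The carbinol remote from the chain is then oxidised selectively with the bulky oxoammonium reagent from TEMPO and PhI(OAc)2, stopped at mono-oxidation, which returns to the route at 14.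
- If the two carbinols still cannot be told apart, F2 can be oxidised fully with MnO2 to F1 and follow the fallback of step 9.

**Step 9.** The SN2 trajectory at the carbinol carbon runs past the branched C1′ and the first methylene of the chain, which the dioxolane holds under that carbon. Substitution may therefore be slow, and attack of acetate at phosphorus (ester with retention) or incomplete conversion may take over. The fallback replaces substitution by an oxidation–reduction sequence and sets out from 14:
- Dess–Martin oxidation gives the enedione F1.
- Reduction with (S)-2-methyl-CBS-oxazaborolidine (cat.) and catecholborane in toluene at −78 °C should give (4S,5R,9R)-9-hydroxy-2,2-dimethyl-4-tetradecyl-1,3-dioxaspiro[4.4]non-7-en-6-one F3. The catalyst enantiomer is the one predicted by the large/small model with the quaternary carbon as the large group. The face of the dioxolane oxygen is the open one, and among additions from that face the catalyst should select the chain-side carbonyl, so hydride arrives there and the hydroxyl ends up trans to the dioxolane oxygen.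
- Acetylation with Ac2O, pyridine and DMAP returns to the route at 15.

**Step 6.** The second elimination may stall at the allylic bromide, the alkoxide may substitute instead of eliminating, or the diene may dimerise during work-up. The fallback changes how the diene is released and sets out from 9. Radical allylic bromination with N-bromosuccinimide (light, PhCF3) gives allylic bromide 11 directly, this time isolated and storable. A single dehydrobromination with DBU in CH2Cl2 at −20 °C, followed by a cold aq. NaHCO3 wash, releases 12 immediately before step 7, so no alkoxide is used and the diene is never stored.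

## Further compounds

F1 | step 7 | (4S)-2,2-dimethyl-4-tetradecyl-1,3-dioxaspiro[4.4]non-7-ene-6,9-dione | CCCCCCCCCCCCCC[C@@H]1OC(C)(C)OC12C(=O)C=CC2=O
F2 | step 8 | (4S)-2,2-dimethyl-4-tetradecyl-1,3-dioxaspiro[4.4]non-7-ene-6,9-diol, both hydroxyls cis to the dioxolane oxygen on the spiro carbon | CCCCCCCCCCCCCC[C@@H]1OC(C)(C)O[C@@]12[C@H](O)C=C[C@@H]2O
F3 | step 9 | (4S,5R,9R)-9-hydroxy-2,2-dimethyl-4-tetradecyl-1,3-dioxaspiro[4.4]non-7-en-6-one | CCCCCCCCCCCCCC[C@@H]1OC(C)(C)O[C@@]12C(=O)C=C[C@H]2O
F0 | step 6 | none | none
A1 | alternative 1 | (4R,5S)-5-[(1S)-1-(benzyloxy)pentadecyl]-5-hydroxy-4-[(4-methoxybenzyl)oxy]cyclopent-2-en-1-one | CCCCCCCCCCCCCC[C@H](OCc1ccccc1)[C@@]2(O)C(=O)C=C[C@H]2OCc3ccc(OC)cc3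
A2 | alternative 2 | (4R,5R)-5-[(1S)-1-(tert-butyldimethylsilyloxy)pentadecyl]-4,5-dihydroxycyclopent-2-en-1-one | CCCCCCCCCCCCCC[C@H](O[Si](C)(C)C(C)(C)C)[C@@]1(O)C(=O)C=C[C@H]1O
A3 | alternative 3 | (4S,5S,6R)-2,2-dimethyl-9-oxo-4-tetradecyl-8-(trimethylsilyl)-1,3-dioxaspiro[4.4]non-7-en-6-yl acetate | CCCCCCCCCCCCCC[C@@H]1OC(C)(C)O[C@@]12C(=O)C([Si](C)(C)C)=C[C@H]2OC(C)=O
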